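## Numbering used throughout

Rings are lettered A (2,4,6-trihydroxyphenoxy end) to E (3,4,5-trihydroxyphenyl end). In each ring C1, C2, C3 carry the adjacent oxygens and C5 the isolated one.

1 4-bromo-2,6-dimethoxyphenol · 2 its MOM ether · 3 syringaldehyde · 4 BC aldehyde, MOM ether · 5 BC aldehyde, free phenol · 6 BCD aldehyde, MOM ether · 7 BCD aldehyde, free phenol · 8 5-bromo-1,2,3-trimethoxybenzene · 9 BCDE aldehyde · 10 BCDE aryl formate · 11 BCDE phenol · 12 dimethyl 3-oxopentanedioate · 13 its dimethyl ketal · 14 potassium half-ester salt · 15 mixed carbonic anhydride · 16 diazoketone · 17 bromomethyl ketone · 18 Dieckmann precursor · 19 ketal-dione · 20 pentamer with aromatic ring A (decamethyl ether) · 21 target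

## Analysis of the target

The target is an achiral pentaaryl tetraether: five benzene rings in a row, four diaryl ether oxygens, twelve free phenols and no stereocentre. The whole problem is therefore one of C–O and C–C constitution. Every ether oxygen runs from C2 of one ring, a carbon flanked by two oxygen-bearing carbons, to C5 of the next, a carbon between two ring hydrogens: A(C2)–O–B(C5), B(C2)–O–C(C5), C(C2)–O–D(C5), D(C2)–O–E(C5). Rings B, C and D are the same 2,6-dihydroxy-1,4-dioxybenzene unit three times over, ring E is a 3,4,5-trihydroxyphenyl group and ring A a 2,4,6-trihydroxyphenoxy group. Each ring is a tetra-oxygenated benzene, so the free polyphenol is very electron-rich and oxidises easily, above all in base; the hydroxyls must stay masked until the last step. The difficulties are three. Every ether bond has a di-ortho-substituted partner. The three identical middle units demand strict control of chain length, because a monomer that is both phenol and aryl halide oligomerises. Twelve masked phenols must be freed at the end without an oxidant or base. The strategy rests on ring A: its oxygens sit on C1, C3 and C5 and its ether oxygen on C2, which is the pattern of a 6-aryloxy-3,5-dioxohexanoate chain closed between its ends. Chain C1, C5 and C3 become ring C1, C3 and C5, and the aryloxy-bearing chain C6 becomes ring C2.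

## Retrosynthetic reasoning

**21 from 20.** The ten O–CH3 bonds of 20 are cut last. Methyl ethers are the one phenol protection that survives every condition of the route: copper-catalysed coupling in hot base, aqueous acid, peracid, alkoxide and diazo chemistry. A boron Lewis acid cleaves them by bromide attack on the methyl carbon; the diaryl ether oxygens offer no sp3 carbon and stay. The forward step has to cleave all ten without oxidising the product.

**20 from 19.** Ring A is taken back to a cyclohexane-1,3-dione with a dimethyl ketal at C5. All three oxygenated carbons are then already at the phloroglucinol oxidation level. The forward step needs only acid to remove one methanol, followed by enolisation; no oxidant touches the electron-rich rings B to E. The methyl ether left on C5 of ring A goes in the final deprotection.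

**19 from 18 (key disconnection).** The C1–C2 bond of ring A is cut. This is the bond between a former ester carbon and the α-carbon of a ketone five atoms away, so the forward reaction is a Dieckmann closure of 18. Cutting here rather than at C3–C4 or C4–C5 keeps the C2–O bond outside the bond-forming event and leaves a precursor whose central carbonyl can be masked as a ketal. The gain is that ring A comes from a cheap acyclic chain and its crowded C2–O bond exists before the ring does. The forward step must enolise at the aryloxy-bearing carbon and acylate on carbon, not on oxygen.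

**18 from 11 and 17.** The O–CH2 bond is cut. The forward reaction is an SN2 displacement on the α-bromoketone 17 by the phenoxide of 11, whose oxygen sits on C5 of ring B between two hydrogens. The bond that would be the hardest diaryl ether of the molecule is thus made on a primary carbon without metal.

**17 from 16, 14 (via 15), 13 and 12.** The chain is cut between its ketone carbon and the bromomethyl carbon, which goes back to acylation of a one-carbon diazo nucleophile by an activated half-ester. 12 supplies the other five carbons with the central carbonyl in place. Ketalisation first makes that carbonyl base-stable; monosaponification then differentiates the two equal ends.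

**11 from 9 (via 10).** The C5–O bond of ring B is traced to a C5–CHO bond, formed forward by peracid oxidation with aryl migration. A formyl group is inert in the copper couplings, lets 3 serve as the ring B building block, and frees the hydroxyl exactly where the chain is attached.

**9 from 7 and 8; 7 from 6, from 5 and 2; 5 from 4, from 3 and 2; 2 from 1.** Each diaryl ether is cut between its oxygen and C5 of the right-hand ring. The nucleophile is then always the di-ortho-methoxy phenoxide and the electrophile always an unhindered bromide, the polarity that copper-catalysed etherification tolerates; the reverse would need substitution at a carbon between two methoxy groups. 1 cannot be used as such, because it carries both reacting functions and would couple with itself. It is capped as the methoxymethyl ether 2, and the chain is grown from ring B towards ring E. Acid hydrolysis releases one new phenol per round, and 8, which has no hydroxyl to free, ends the chain.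

## Alternatives that were turned down

**Alternative 1:** The eight phenolic C–O bonds at C1 and C3 of rings A to D are traced back to C–CHO bonds, giving the octa-aldehyde A2. In the forward key step a peracid converts all eight formyl groups into formates by aryl migration and methanolysis gives the tetrabenzyl ether A1; hydrogenolysis would finish.
- For: in A2 every C2 of rings A to D lies between two formyl groups, which activates exactly the crowded carbon for nucleophilic aromatic substitution. The hindered ethers can then form without copper, and the activating groups afterwards become the oxygens. Hydrogenolysis is a gentler end than a boron Lewis acid. On both points A1 is stronger than the chosen route.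
- Against: eight aryl migrations must succeed in one molecule. Each ring carries two formyl groups, so the first oxidation on a ring takes place on an arene that still bears an acceptor, where hydride migration to the carboxylic acid competes. Any formate cleaved early exposes an electron-rich phenol to peracid, and one failure among eight gives a product that cannot be separated. The ring monomers for A2 are again phenol and activated aryl halide in one molecule, so the chain-length problem returns.
- Comparison: the chosen route needs a single peracid oxidation, on 9, whose formyl ring carries three donors and no second acceptor. It pays with the harsher final deprotection.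

**Alternative 2:** Both ether bonds of ring C are cut. Ring C enters as the cyclopentadienylruthenium complex A4 (divalent ruthenium) of 2,5-dichloro-1,3-dimethoxybenzene. In one pot the phenoxide of the AB dimer A5 displaces the C5 chloride and the phenoxide of the DE dimer A6 then displaces the C2 chloride, giving complex A3; decomplexation and demethylation follow.
- For: it is the most convergent plan (2 + 1 + 2) and has a much shorter longest linear sequence. The cationic metal makes even an electron-rich, hindered chloroarene react with phenoxides under mild conditions. On convergence and on mildness of ether formation it is stronger than the chosen route.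
- Against: the order of the two substitutions rests only on the steric difference between the chlorides. Any crossover gives pentamers of the same mass and polarity with the wrong dimer on the wrong carbon. After the first substitution the ring is more electron-rich, and the remaining chloride sits between two methoxy groups. Ruthenium is stoichiometric. A5 and A6 still need the same hindered etherification, and the end is the same Lewis-acid demethylation with twelve methyl ethers, not ten.
- Comparison: the chosen route is linear, but each ether bond is formed between one defined phenol and one defined bromide, so no regiochemical question arises. That certainty of constitution is what it offers in place of convergence.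

**Alternative 3:** Ring E is dismantled across C1–C6 and C4–C5 into 3-ethoxy-4-methoxycyclobut-2-enone A8 and the tetrameric aryl ethynyl ether A9. On heating, A8 opens to a vinylketene, adds the alkyne, and the new cyclobutenone opens and closes (Danheiser benzannulation) to the pentamer A7 with a free C1 hydroxyl on ring E.
- For: the 1,2,3-trioxygenated ring forms with full regiocontrol and without reagents, and the D(C2)–O–E(C5) bond needs no coupling because its oxygen is already on the alkyne. In concept it equals the chosen route: a terminal ring built onto a phenol oxygen.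
- Against: ring E is the one ring that can be bought fully oxygenated as 8, and its attachment is the coupling with the least functionality at stake. A9 still contains all other hindered ethers and is an aryl ynol ether, which needs several steps from the phenol and is labile to heat and water. A8 also has to be made in several steps.
- Comparison: the chosen route builds its terminal ring from 12, a bulk chemical, attaches the chain in one SN2 step and closes the ring by ionic chemistry at or below room temperature. It forgoes the pericyclic cascade in return for cheap reagents and an easily made precursor.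

Key step: step 13

Assumption: 1, 3, 8 and 12 are taken as purchasable; 19 is drawn as the diketone although it should exist largely as its enol.

## Route

Step 1
Reactants: 1 4-bromo-2,6-dimethoxyphenol
Product: 2 5-bromo-1,3-dimethoxy-2-(methoxymethoxy)benzene
Conditions: NaH, DMF, 0 °C; MOMCl, 0 °C → rt
Reagents that add atoms: chloromethyl methyl ether (MOMCl), COCCl
Why: Williamson-type O-alkylation of the sodium phenoxide with a very reactive α-chloro ether; capping the hydroxyl turns the bifunctional bromophenol into a pure aryl bromide that can no longer couple with itself under copper catalysis.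

Step 2
Reactants: 3 syringaldehyde (4-hydroxy-3,5-dimethoxybenzaldehyde); 2 5-bromo-1,3-dimethoxy-2-(methoxymethoxy)benzene
Product: 4 4-[3,5-dimethoxy-4-(methoxymethoxy)phenoxy]-3,5-dimethoxybenzaldehyde
Conditions: CuI (10 mol%), picolinic acid (20 mol%), K3PO4, DMSO, 100 °C
Reagents that add atoms: none
Why: Ligand-accelerated Ullmann diaryl ether synthesis with CuI (monovalent copper); the hindered partner is the phenoxide and the bromide of 2 sits between two hydrogens, the polarity this reaction tolerates. The aldehyde has no α-hydrogen and the MOM acetal is stable to base.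

Step 3
Reactants: 4 4-[3,5-dimethoxy-4-(methoxymethoxy)phenoxy]-3,5-dimethoxybenzaldehyde
Product: 5 4-(4-hydroxy-3,5-dimethoxyphenoxy)-3,5-dimethoxybenzaldehyde
Conditions: 6 M HCl, THF, 50 °C
Reagents that add atoms: none
Why: Acid hydrolysis of the formaldehyde acetal frees the C2 hydroxyl of ring C; aryl methyl ethers, the diaryl ether and the aldehyde do not react with aqueous acid at this temperature.

Step 4
Reactants: 5 4-(4-hydroxy-3,5-dimethoxyphenoxy)-3,5-dimethoxybenzaldehyde; 2 5-bromo-1,3-dimethoxy-2-(methoxymethoxy)benzene
Product: 6 4-{4-[3,5-dimethoxy-4-(methoxymethoxy)phenoxy]-3,5-dimethoxyphenoxy}-3,5-dimethoxybenzaldehyde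
Conditions: CuI (10 mol%), picolinic acid (20 mol%), K3PO4, DMSO, 100 °C
Reagents that add atoms: none
Why: Second Ullmann etherification of the same type; 5 holds the only free phenol and 2 the only halide, so the chain can grow by exactly one unit.

Step 5
Reactants: 6 4-{4-[3,5-dimethoxy-4-(methoxymethoxy)phenoxy]-3,5-dimethoxyphenoxy}-3,5-dimethoxybenzaldehyde
Product: 7 4-[4-(4-hydroxy-3,5-dimethoxyphenoxy)-3,5-dimethoxyphenoxy]-3,5-dimethoxybenzaldehyde
Conditions: 6 M HCl, THF, 50 °C
Reagents that add atoms: none
Why: Same MOM acetal hydrolysis as in step 3, now freeing the C2 hydroxyl of ring D.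

Step 6
Reactants: 7 4-[4-(4-hydroxy-3,5-dimethoxyphenoxy)-3,5-dimethoxyphenoxy]-3,5-dimethoxybenzaldehyde; 8 5-bromo-1,2,3-trimethoxybenzene
Product: 9 4-{4-[3,5-dimethoxy-4-(3,4,5-trimethoxyphenoxy)phenoxy]-3,5-dimethoxyphenoxy}-3,5-dimethoxybenzaldehyde
Conditions: CuI (10 mol%), picolinic acid (20 mol%), K3PO4, DMSO, 100 °C; 8 in excess
Reagents that add atoms: none
Why: Third Ullmann etherification; 8 brings ring E with all three oxygens in place and has no hydroxyl, so chain growth stops at the tetramer.

Step 7
Reactants: 9 4-{4-[3,5-dimethoxy-4-(3,4,5-trimethoxyphenoxy)phenoxy]-3,5-dimethoxyphenoxy}-3,5-dimethoxybenzaldehyde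
Product: 11 4-{4-[3,5-dimethoxy-4-(3,4,5-trimethoxyphenoxy)phenoxy]-3,5-dimethoxyphenoxy}-3,5-dimethoxyphenol, via aryl formate 10 (not isolated)
Conditions: mCPBA, CH2Cl2, 0 °C → rt; aq NaHCO3 wash; K2CO3 (cat.), MeOH, rt
Reagents that add atoms: meta-chloroperbenzoic acid (mCPBA), OOC(=O)c1cccc(Cl)c1
Why: Dakin-type Baeyer–Villiger oxidation; in the peracid adduct the aryl group, which carries a para aryloxy donor, migrates in preference to hydride, as in the standard conversion of 3,4,5-trialkoxybenzaldehydes into phenols. Methanolysis of formate 10 frees the hydroxyl on C5 of ring B.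

Step 8
Reactants: 12 dimethyl 3-oxopentanedioate
Product: 13 dimethyl 3,3-dimethoxypentanedioate
Conditions: HC(OMe)3, MeOH, TsOH·H2O (cat.), rt; NaOMe quench before concentration
Reagents that add atoms: trimethyl orthoformate, COC(OC)OC; methanol, CO
Why: Acid-catalysed ketalisation with the orthoformate as water scavenger; neutralising before concentration keeps the ketal from losing methanol to the conjugated enol ether.

Step 9
Reactants: 13 dimethyl 3,3-dimethoxypentanedioate
Product: 14 potassium 3,3,5-trimethoxy-5-oxopentanoate
Conditions: KOH (1.0 equiv), MeOH–H2O, 0 °C → rt; Et2O wash; lyophilise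
Reagents that add atoms: potassium hydroxide, [K+].[OH-]
Why: Monosaponification of a symmetric diester; the first carboxylate formed repels hydroxide and slows the second hydrolysis, and the ketal is inert to base. Keeping the product as its salt avoids a free carboxylic acid next to the ketal.

Step 10
Reactants: 14 potassium 3,3,5-trimethoxy-5-oxopentanoate
Product: 16 methyl 6-diazo-3,3-dimethoxy-5-oxohexanoate, via mixed carbonic anhydride 15 (not isolated)
Conditions: i-BuOCOCl, N-methylmorpholine (cat.), THF–MeCN, −15 °C; CH2N2, Et2O, −15 → 0 °C
Reagents that add atoms: diazomethane, C=[N+]=[N-]; isobutyl chloroformate, CC(C)COC(Cl)=O (its atoms stay in 15 only)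
Why: Mixed-anhydride activation followed by C-acylation of diazomethane, the first stage of the Arndt–Eistert sequence; no strong acid is formed, so the ketal is not at risk.

Step 11
Reactants: 16 methyl 6-diazo-3,3-dimethoxy-5-oxohexanoate
Product: 17 methyl 6-bromo-3,3-dimethoxy-5-oxohexanoate
Conditions: HBr (33% in AcOH, 1.0 equiv), Et2O, −30 °C, 10 min; aq NaHCO3
Reagents that add atoms: hydrogen bromide, Br
Why: Protonation of the diazo carbon and displacement of N2 by bromide is the standard route from diazoketones to bromomethyl ketones. The acid is consumed as it is added, and a ketal flanked by two electron-withdrawing CH2C=O groups ionises slowly at this temperature.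

Step 12
Reactants: 11 4-{4-[3,5-dimethoxy-4-(3,4,5-trimethoxyphenoxy)phenoxy]-3,5-dimethoxyphenoxy}-3,5-dimethoxyphenol; 17 methyl 6-bromo-3,3-dimethoxy-5-oxohexanoate
Product: 18 methyl 6-(BCDE aryloxy)-3,3-dimethoxy-5-oxohexanoate (BCDE as nonamethyl ether)
Conditions: K2CO3, acetone, rt
Reagents that add atoms: none
Why: Williamson ether synthesis; the unhindered phenoxide on C5 of ring B displaces bromide from an α-bromoketone, one of the fastest SN2 electrophiles. This forms on a primary carbon the C–O bond that becomes the crowded C2–O bond of ring A.

Step 13
Reactants: 18 methyl 6-(BCDE aryloxy)-3,3-dimethoxy-5-oxohexanoate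
Product: 19 2-(BCDE aryloxy)-5,5-dimethoxycyclohexane-1,3-dione
Conditions: t-BuOK (2.2 equiv), THF (0.02 M), −20 °C → rt; AcOH (2.2 equiv), 0 °C
Reagents that add atoms: none
Why: This is a Dieckmann (intramolecular Claisen) condensation of a 5-oxohexanoate to a cyclohexane-1,3-dione, a known reaction type. tert-Butoxide removes the most acidic C–H of 18, on the CH2 between the ketone and the aryloxy oxygen (chain C6); the enolate carbon adds to the ester carbonyl (chain C1) and loss of methoxide forms the C1–C2 bond of ring A, after which the second equivalent of base converts the 1,3-dione into its enolate and makes the closure irreversible. The ring closes in the 6-(enolendo)-exo-trig mode, which is stereoelectronically allowed, and the geminal methoxy groups on chain C3 bend the chain towards closure. Site selectivity comes from the substrate: the enolates at chain C4 and C2 could only close four-membered rings and so have no productive outlet. C-acylation wins over O-acylation because O-attack of the ketone enolate would give only a non-conjugated enol lactone that alkoxide reopens; the ketal at chain C3 interrupts the conjugation that makes a hydroxypyranone a sink for the unmasked 3,5-dioxo ester, and it keeps the ester out of a β-keto ester enolate. Dilution suppresses intermolecular condensation. No stereocentre is created, since C2 of 19 carries two identical ring arms.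

Step 14
Reactants: 19 2-(BCDE aryloxy)-5,5-dimethoxycyclohexane-1,3-dione
Product: 20 2-(BCDE aryloxy)-5-methoxybenzene-1,3-diol
Conditions: camphorsulfonic acid (10 mol%), toluene, 4 Å MS, 60 °C
Reagents that add atoms: none
Why: Acid-catalysed loss of one methanol from the ketal gives the 5-methoxycyclohexenedione, the keto tautomer of the resorcinol, and enolisation aromatises ring A. The ring carbons are already at the phloroglucinol oxidation level, so no oxidant is needed.

Step 15
Reactants: 20 2-(BCDE aryloxy)-5-methoxybenzene-1,3-diol
Product: 21 target dodecaphenol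
Conditions: BBr3 (30 equiv), CH2Cl2, −78 °C → rt; MeOH then H2O, 0 °C; reversed-phase chromatography with degassed solvents under argon
Reagents that add atoms: none
Why: Lewis-acid cleavage of aryl methyl ethers; each methoxy oxygen binds boron and bromide attacks the methyl carbon (SN2), while the diaryl ethers have no sp3 carbon and stay intact. Hydrolysis of the aryl borates frees the twelve phenols.

## Compound list

1 | 4-bromo-2,6-dimethoxyphenol | COc1cc(Br)cc(OC)c1O | starting material
2 | 5-bromo-1,3-dimethoxy-2-(methoxymethoxy)benzene | COCOc1c(OC)cc(Br)cc1OC | intermediate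
3 | syringaldehyde (4-hydroxy-3,5-dimethoxybenzaldehyde) | COc1cc(C=O)cc(OC)c1O | starting material
4 | 4-[3,5-dimethoxy-4-(methoxymethoxy)phenoxy]-3,5-dimethoxybenzaldehyde | O=Cc1cc(OC)c(Oc2cc(OC)c(OCOC)c(OC)c2)c(OC)c1 | intermediate
5 | 4-(4-hydroxy-3,5-dimethoxyphenoxy)-3,5-dimethoxybenzaldehyde | O=Cc1cc(OC)c(Oc2cc(OC)c(O)c(OC)c2)c(OC)c1 | intermediate
6 | 4-{4-[3,5-dimethoxy-4-(methoxymethoxy)phenoxy]-3,5-dimethoxyphenoxy}-3,5-dimethoxybenzaldehyde | O=Cc1cc(OC)c(Oc2cc(OC)c(Oc3cc(OC)c(OCOC)c(OC)c3)c(OC)c2)c(OC)c1 | intermediate
7 | 4-[4-(4-hydroxy-3,5-dimethoxyphenoxy)-3,5-dimethoxyphenoxy]-3,5-dimethoxybenzaldehyde | O=Cc1cc(OC)c(Oc2cc(OC)c(Oc3cc(OC)c(O)c(OC)c3)c(OC)c2)c(OC)c1 | intermediate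
8 | 5-bromo-1,2,3-trimethoxybenzene | COc1cc(Br)cc(OC)c1OC | starting material
9 | 4-{4-[3,5-dimethoxy-4-(3,4,5-trimethoxyphenoxy)phenoxy]-3,5-dimethoxyphenoxy}-3,5-dimethoxybenzaldehyde (BCDE aldehyde) | O=Cc1cc(OC)c(Oc2cc(OC)c(Oc3cc(OC)c(Oc4cc(OC)c(OC)c(OC)c4)c(OC)c3)c(OC)c2)c(OC)c1 | intermediate
10 | BCDE aryl formate (formate ester of 11) | O=COc1cc(OC)c(Oc2cc(OC)c(Oc3cc(OC)c(Oc4cc(OC)c(OC)c(OC)c4)c(OC)c3)c(OC)c2)c(OC)c1 | intermediate (not isolated)
11 | 4-{4-[3,5-dimethoxy-4-(3,4,5-trimethoxyphenoxy)phenoxy]-3,5-dimethoxyphenoxy}-3,5-dimethoxyphenol (BCDE phenol) | Oc1cc(OC)c(Oc2cc(OC)c(Oc3cc(OC)c(Oc4cc(OC)c(OC)c(OC)c4)c(OC)c3)c(OC)c2)c(OC)c1 | intermediate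
12 | dimethyl 3-oxopentanedioate | COC(=O)CC(=O)CC(=O)OC | starting material
13 | dimethyl 3,3-dimethoxypentanedioate | COC(=O)CC(OC)(OC)CC(=O)OC | intermediate
14 | potassium 3,3,5-trimethoxy-5-oxopentanoate | COC(=O)CC(OC)(OC)CC(=O)[O-].[K+] | intermediate
15 | isobutoxycarbonyl 3,3,5-trimethoxy-5-oxopentanoate (mixed carbonic anhydride) | COC(=O)CC(OC)(OC)CC(=O)OC(=O)OCC(C)C | intermediate (not isolated)
16 | methyl 6-diazo-3,3-dimethoxy-5-oxohexanoate | COC(=O)CC(OC)(OC)CC(=O)C=[N+]=[N-] | intermediate
17 | methyl 6-bromo-3,3-dimethoxy-5-oxohexanoate | COC(=O)CC(OC)(OC)CC(=O)CBr | intermediate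
18 | methyl 6-(BCDE aryloxy)-3,3-dimethoxy-5-oxohexanoate | COC(=O)CC(OC)(OC)CC(=O)COc1cc(OC)c(Oc2cc(OC)c(Oc3cc(OC)c(Oc4cc(OC)c(OC)c(OC)c4)c(OC)c3)c(OC)c2)c(OC)c1 | intermediate
19 | 2-(BCDE aryloxy)-5,5-dimethoxycyclohexane-1,3-dione | COC1(OC)CC(=O)C(Oc2cc(OC)c(Oc3cc(OC)c(Oc4cc(OC)c(Oc5cc(OC)c(OC)c(OC)c5)c(OC)c4)c(OC)c3)c(OC)c2)C(=O)C1 | intermediate
20 | 2-(BCDE aryloxy)-5-methoxybenzene-1,3-diol (decamethyl ether of the target) | COc1cc(O)c(Oc2cc(OC)c(Oc3cc(OC)c(Oc4cc(OC)c(Oc5cc(OC)c(OC)c(OC)c5)c(OC)c4)c(OC)c3)c(OC)c2)c(O)c1 | intermediate
21 | target, CNP0308003.0 | Oc1cc(O)c(Oc2cc(O)c(Oc3cc(O)c(Oc4cc(O)c(Oc5cc(O)c(O)c(O)c5)c(O)c4)c(O)c3)c(O)c2)c(O)c1 | target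

## Step count and least certain steps

Total: 15 steps. Longest linear sequence: 11 steps (steps 1–7 and 12–15, from 1). The chain branch (steps 8–11) joins at step 12.

**Step 13 (key step).** The most likely failure is β-elimination of methoxide from the ketal through the enolates at chain C2 or C4, running ahead of ring closure. The conjugated enol ether that results makes the ester less electrophilic and opens the way to lactonisation through the ketone enol oxygen. Elimination towards chain C4 is not fatal, since that isomer can still close and then gives the aromatic ring directly; elimination towards chain C2 with the wrong double-bond geometry is.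

The fallback gives up the chain closure and takes ring A from a fourth aldehyde-bearing aryl unit, using only reactions already in the route. It sets out from 7, whose aldehyde ring then serves as ring A. 7 is coupled with 2 (CuI, picolinic acid, K3PO4, DMSO) to the tetramer MOM ether aldehyde F1. Aqueous HCl in THF gives the tetramer phenol aldehyde F2, and coupling with 8 gives the pentamer aldehyde F3. mCPBA converts F3 into the pentamer formate F4, which is methanolysed without isolation to the pentamer phenol F5 (free hydroxyl on C5 of ring A, eleven methyl ethers). BBr3 as in step 15 brings the sequence back to the route at 21.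

**Step 11.** The most likely failure is acid-induced loss of the ketal, by ionisation and elimination to the enol ether or by hydrolysis, competing with protonation of the diazo carbon.

The fallback avoids acid and sets out from 14. By way of the mixed anhydride 15 and N,O-dimethylhydroxylamine hydrochloride with N-methylmorpholine, 14 is converted into methyl 5-[methoxy(methyl)amino]-3,3-dimethoxy-5-oxopentanoate F6. Chloromethyllithium (ICH2Cl, MeLi·LiBr, THF, −78 °C) adds to the N-methoxy-N-methylamide, which is the more reactive acyl group and gives a stable chelated adduct, to give methyl 6-chloro-3,3-dimethoxy-5-oxohexanoate F7. F7 alkylates 11 (K2CO3, NaI cat., acetone) and the sequence returns at 18.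

**Step 6.** This is the hardest of the three copper couplings: the largest hindered phenoxide meets the most electron-rich bromide. The likely failure is slow turnover, with protodebromination of 8 and degradation of the aldehyde over long heating.

The fallback replaces copper catalysis by metal-free arylation with a diaryliodonium salt and sets out from 7. 5-Iodo-1,2,3-trimethoxybenzene is oxidised with mCPBA and TsOH·H2O and trapped with 1,3,5-trimethoxybenzene to give (3,4,5-trimethoxyphenyl)(2,4,6-trimethoxyphenyl)iodonium tosylate F8. The potassium phenoxide of 7 (t-BuOK, toluene) attacks iodine, and ligand coupling transfers the less electron-rich 3,4,5-trimethoxyphenyl group, returning at 9.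

**Step 15.** The likely failures are incomplete cleavage, as partly demethylated borates precipitate before all ten ethers have reacted, and air oxidation of the polyphenol during isolation.

The fallback changes the isolation and sets out from 20. After BBr3 the crude product is acetylated (Ac2O, pyridine) to the dodecaacetate F9, which is stable, can be purified on silica and separated from under-cleaved material. Acid-catalysed methanolysis (AcCl cat., MeOH, argon) then returns to the route at 21 without base or oxidant.

## Further compounds

F1 | step 13 | 4-(4-{4-[3,5-dimethoxy-4-(methoxymethoxy)phenoxy]-3,5-dimethoxyphenoxy}-3,5-dimethoxyphenoxy)-3,5-dimethoxybenzaldehyde (tetramer MOM ether aldehyde) | O=Cc1cc(OC)c(Oc2cc(OC)c(Oc3cc(OC)c(Oc4cc(OC)c(OCOC)c(OC)c4)c(OC)c3)c(OC)c2)c(OC)c1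
F2 | step 13 | 4-{4-[4-(4-hydroxy-3,5-dimethoxyphenoxy)-3,5-dimethoxyphenoxy]-3,5-dimethoxyphenoxy}-3,5-dimethoxybenzaldehyde (tetramer phenol aldehyde) | O=Cc1cc(OC)c(Oc2cc(OC)c(Oc3cc(OC)c(Oc4cc(OC)c(O)c(OC)c4)c(OC)c3)c(OC)c2)c(OC)c1
F3 | step 13 | pentamer aldehyde (formyl on C5 of ring A, eleven methyl ethers) | O=Cc1cc(OC)c(Oc2cc(OC)c(Oc3cc(OC)c(Oc4cc(OC)c(Oc5cc(OC)c(OC)c(OC)c5)c(OC)c4)c(OC)c3)c(OC)c2)c(OC)c1
F4 | step 13 | pentamer aryl formate (formate ester of F5) | O=COc1cc(OC)c(Oc2cc(OC)c(Oc3cc(OC)c(Oc4cc(OC)c(Oc5cc(OC)c(OC)c(OC)c5)c(OC)c4)c(OC)c3)c(OC)c2)c(OC)c1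
F5 | step 13 | pentamer phenol (free hydroxyl on C5 of ring A, undecamethyl ether of the target) | Oc1cc(OC)c(Oc2cc(OC)c(Oc3cc(OC)c(Oc4cc(OC)c(Oc5cc(OC)c(OC)c(OC)c5)c(OC)c4)c(OC)c3)c(OC)c2)c(OC)c1
F6 | step 11 | methyl 5-[methoxy(methyl)amino]-3,3-dimethoxy-5-oxopentanoate | COC(=O)CC(OC)(OC)CC(=O)N(C)OC
F7 | step 11 | methyl 6-chloro-3,3-dimethoxy-5-oxohexanoate | COC(=O)CC(OC)(OC)CC(=O)CCl
F8 | step 6 | (3,4,5-trimethoxyphenyl)(2,4,6-trimethoxyphenyl)iodonium 4-methylbenzenesulfonate | COc1cc([I+]c2c(OC)cc(OC)cc2OC)cc(OC)c1OC.Cc1ccc(S(=O)(=O)[O-])cc1
F9 | step 15 | dodecaacetate of the target | CC(=O)Oc1cc(OC(C)=O)c(Oc2cc(OC(C)=O)c(Oc3cc(OC(C)=O)c(Oc4cc(OC(C)=O)c(Oc5cc(OC(C)=O)c(OC(C)=O)c(OC(C)=O)c5)c(OC(C)=O)c4)c(OC(C)=O)c3)c(OC(C)=O)c2)c(OC(C)=O)c1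
A1 | alternative 1 | tetra-O-benzyl ether of the target (benzyl on A5 and on the three ring E oxygens) | Oc1cc(OCc6ccccc6)cc(O)c1Oc1cc(O)c(Oc2cc(O)c(Oc3cc(O)c(Oc4cc(OCc6ccccc6)c(OCc6ccccc6)c(OCc6ccccc6)c4)c(O)c3)c(O)c2)c(O)c1
A2 | alternative 1 | octa-aldehyde pentamer (formyl on C1 and C3 of rings A to D, benzyl on A5 and on ring E) | O=Cc1cc(OCc6ccccc6)cc(C=O)c1Oc1cc(C=O)c(Oc2cc(C=O)c(Oc3cc(C=O)c(Oc4cc(OCc6ccccc6)c(OCc6ccccc6)c(OCc6ccccc6)c4)c(C=O)c3)c(C=O)c2)c(C=O)c1
A3 | alternative 2 | cyclopentadienylruthenium complex (on ring C) of the dodecamethyl ether of the target, hexafluorophosphate | COc1cc(OC)c(Oc2cc(OC)c(Oc3cc(OC)c(Oc4cc(OC)c(Oc5cc(OC)c(OC)c(OC)c5)c(OC)c4)c(OC)c3)c(OC)c2)c(OC)c1.[cH-]1cccc1.[Ru+2].F[P-](F)(F)(F)(F)F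
A4 | alternative 2 | cyclopentadienylruthenium complex of 2,5-dichloro-1,3-dimethoxybenzene, hexafluorophosphate | COc1cc(Cl)cc(OC)c1Cl.[cH-]1cccc1.[Ru+2].F[P-](F)(F)(F)(F)F
A5 | alternative 2 | 2,6-dimethoxy-4-(2,4,6-trimethoxyphenoxy)phenol (AB dimer) | COc1cc(OC)c(Oc2cc(OC)c(O)c(OC)c2)c(OC)c1
A6 | alternative 2 | 3,5-dimethoxy-4-(3,4,5-trimethoxyphenoxy)phenol (DE dimer) | COc1cc(Oc2c(OC)cc(O)cc2OC)cc(OC)c1OC
A7 | alternative 3 | pentamer with free C1 hydroxyl on ring E, C2 methyl and C3 ethyl ethers, all other oxygens methylated | CCOc1cc(Oc2c(OC)cc(Oc3c(OC)cc(Oc4c(OC)cc(Oc5c(OC)cc(OC)cc5OC)cc4OC)cc3OC)cc2OC)cc(O)c1OC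
A8 | alternative 3 | 3-ethoxy-4-methoxycyclobut-2-enone | CCOC1=CC(=O)C1OC
A9 | alternative 3 | ethynyl ether of the ring A to D tetramer (octamethyl ether) | C#COc1c(OC)cc(Oc2c(OC)cc(Oc3c(OC)cc(Oc4c(OC)cc(OC)cc4OC)cc3OC)cc2OC)cc1OC
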